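Which flask leads in mono adduct share after 2.5 d?

| setting | Sunday's | Saturday's | north | north-east | east |
|---|---|---|---|---|---|
| substrate | 0.14 M | 0.22 M | 0.10 M | 0.10 M | 0.10 M |
| reagent | 1.1 equiv | 1.1 equiv | 1.10 equiv | 1.10 equiv | 1.10 equiv |
| temperature | 15 °C | 45 °C | 45 °C | 20 °C | 70 °C |
| remark | run made earlier | run made earlier |  |  |  |
| time |  |  | 2.5 d | 2.5 d | 2.5 d |

- Sunday's (time / d: mono adduct / %, double product / %): 1.67: 30.4, 7.0; 5.00: 41.3, 19.7; 10.0: 41.7, 27.4; 12.0: 41.7, 29.3
- Saturday's (time / d: mono adduct / %, double product / %): 0.417: 39.5, 32.2; 1.04: 37.8, 33.8; 2.08: 35.7, 29.3; 3.00: 34.4, 29.7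

(readings scatter by 1 percentage point)

- which flask leads in share of mono adduct in all that became mono adduct or double product or tris adduct or tetra adduct or isomer of the product ("all alike" within 1.5 percentage points) (north / north-east / east / all alike)
- share of mono adduct in all that became mono adduct or double product or tris adduct or tetra adduct or isomer of the product, north
- share of mono adduct in all that became mono adduct or double product or tris adduct or tetra adduct or isomer of the product, north-east
- share of mono adduct in all that became mono adduct or double product or tris adduct or tetra adduct or isomer of the product, east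



In Sunday's run mono adduct stands still near 41.7% from 10.0 d, with substrate at 30.9% by difference. Reckoning with the two additions, a standing mono adduct means the first makes it as fast as the second removes it. So the second rate constant over the first equals c(substrate)/c(mono adduct), which reads 0.741. We call this κ, the selectivity factor. Integrating the two additions gives share = (a^κ − a)/((1 − κ)(1 − a)), where a is the fraction of substrate left.

For a we work in powers of ten. Plain second-order reckoning gives 0.106 L mol⁻¹ h⁻¹ from Sunday's first reading and 1.15 L mol⁻¹ h⁻¹ from Saturday's, 1.04 decades apart. Saturday's value may read low, since mono adduct plus double product in that run reads 71.7% at the first reading and 71.6% at the second. North-east sits 0.167 of the way up that span, so we put its constant at 0.158 L mol⁻¹ h⁻¹. Our estimate for north-east is then a = 51.3% and a share of 76.7%.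

Saturday's mono adduct plus double product stops growing after its first reading, and at equal c(substrate) times time we expect north to reach that point at about 0.917 d, sooner than 2.5 d. East is hotter than north. For both we assume Saturday's range, 48.0% to 53.7%, so we expect north-east to lead.

The forecast names north-east, with 50% for north, 75% for north-east and 30% for east, the last resting on “an extrapolated and uncertain rate”, and there it stands below our range. The flasks give 48.4% for north, 73.7% for north-east and 50.4% for east, so north-east leads.

    substrate + reagent → mono adduct (k = 25.0 L mol⁻¹ h⁻¹, Ea = 83.0 kJ mol⁻¹)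
    reagent + mono adduct → double product (k = 20.0 L mol⁻¹ h⁻¹, Ea = 84.0 kJ mol⁻¹)
    reagent + double product → tris adduct (k = 1.90 L mol⁻¹ h⁻¹, Ea = 93.0 kJ mol⁻¹)
    reagent + tris adduct → tetra adduct (k = 58.0 L mol⁻¹ h⁻¹, Ea = 77.0 kJ mol⁻¹)
    mono adduct ⇌ isomer of the product (K = 0.110, k = 0.0860 h⁻¹, Ea = 99.0 kJ mol⁻¹, ΔH = −23.0 kJ mol⁻¹)
    2 reagent → self-condensation product (k = 0.380 L mol⁻¹ h⁻¹, Ea = 83.0 kJ mol⁻¹)
    reagent ⇌ dormant form (K = 0.700, k = 0.0480 h⁻¹, Ea = 111 kJ mol⁻¹, ΔH = −27.0 kJ mol⁻¹)
    (constants at 70 °C)

At 2.50 d north-east holds substrate 48.1%, less than our 51.3%, and κ at that value gives 74.7%. The neighbouring flask, north-east with 0.440 equiv of reagent, ends with substrate 75.0%. The same κ gives it 89.6%, and the flask gives 88.7%.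

(The numbers in the tables stem from a simulated flask for an exercise, and the scatter is random.)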